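# (2S)-5,6,7,3',4',5'-Hexamethoxyflavanone (6): synthesis proposal

## Analysis of the target

Compound 6 is (2S)-5,6,7-trimethoxy-2-(3,4,5-trimethoxyphenyl)-2,3-dihydro-4H-chromen-4-one. It is a flavanone in which the electron-rich benzene ring A is fused through C4a–C8a to the dihydropyranone ring C, and ring C carries the aryl ring B at C2. C2 is the only stereocenter. The SMILES lists its neighbours as C1', H, O1, C3 with @@, which reads as S with the priorities O1 > C1' > C3 > H, so only one absolute configuration has to be controlled. This center is benzylic, bears the aryloxy oxygen O1 and lies β to the C4 carbonyl. Base or hot acid therefore cleaves O1–C2 by a retro-oxa-Michael reaction to an achiral open enone, which recloses without memory. The difficulty is not connectivity but making and keeping one labile center.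

The six aryl methyl ethers are robust, with one exception: the C5 methoxy group, peri to C4=O, is prone to chelation-assisted cleavage by hard Lewis acids. Ring A is also easily oxidised.

The plan is built on the bond C2–C1'.
- It is the only bond at the stereocenter that lies outside ring C.
- Ring B behind it is locally twofold symmetric and unsubstituted at C2' and C6'.
- The cut leaves the flat, achiral enone O1–C2=C3–C4=O of a chromone, whose electrophilic terminus is exactly C2.

A second feature concerns ring A (O1 at C8a, H at C8, methoxy at C5, C6 and C7). It maps onto a phenol with a mirror plane whose two free ring positions are equivalent, so the C4–C4a bond raises no regiochemical question.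

## Retrosynthetic reasoning

**Cut C2–C1' (6 ⇒ 4 + 5).** Cutting O1–C2 or C2–C3 would open ring C and lead back into the open-chain enone manifold through which 6 racemises. Cutting C2–C1' leaves ring C closed.
- The precursor is reduced to the planar, achiral chromone 4 and the commercial boronic acid 5.
- The two halves are joined and the only stereocenter is set in the same operation.
- This is the last step, so C2 never meets base or strong acid, and no protecting group is needed.

The forward reaction has four tasks. It must deliver the aryl group to C2 and not to C4. It must tell apart the two faces of a flat heterocycle by catalyst control alone. It must protonate the resulting enolate faster than the enolate expels O1. It must run in a neutral medium.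

**Cut O1–C2 and C2=C3 in ring C of the chromone (4 ⇒ 3 ⇒ 2).** C2 of 4 is a single carbon at the formyl oxidation level, inserted between the methyl group of an o-hydroxyaryl methyl ketone and its phenolic oxygen. This cut keeps all substituents of ring A in place and needs no stereocontrol. In the forward sense a C1 electrophile condenses on the methyl ketone of 2 to give the enaminone 3. Acid then exchanges the amine for the phenolic oxygen with ring closure.

**Cut C4–C4a (2 ⇒ 1).** Removing the acetyl group from 2 gives phenol 1. Its only free ring positions, C2 and C6, are interchanged by the mirror plane through C1 and C4. Each is ortho to the hydroxyl group and ortho or para to two methoxy groups. The forward C-acylation can therefore give only one regioisomer, and the 5,6,7-trimethoxy pattern of ring A is bought rather than built.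

## Alternatives that were turned down

**Alternative 1:** the textbook route, disconnection O1–C2. Claisen–Schmidt condensation of 2 with 3,4,5-trimethoxybenzaldehyde A1 would give the 2'-hydroxychalcone A2. The key step would be an enantioselective 6-endo-trig oxa-Michael closure of A2, with a chiral base/hydrogen-bond donor or an enzyme of the chalcone isomerase class. It was turned down for these reasons.
- The bond formed is the same bond that breaks when 6 racemises. By microscopic reversibility, a catalyst that lowers the barrier to closure also lowers the barrier to opening. The enantiomeric purity is then only kinetic and drifts toward the racemate.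
- The β-carbon of A2 is a weak acceptor because ring B is a donor, and the phenol is tied up in a hydrogen bond to the carbonyl.
- The usual remedy is an activating ester at C3, as in the alkylidene β-keto ester A3. It has to be installed and then removed by acidolysis and decarboxylation, at least two extra steps.
- An isomerase pocket is shaped for hydroxylated chalcones. Six methoxy groups remove those hydrogen-bond contacts and add bulk.

**Alternative 2:** disconnection C2–H, with ring C built by a three-component reaction. Carbonylative Sonogashira coupling and cyclisation of 2-iodo-3,4,5-trimethoxyphenol A4 with 5-ethynyl-1,2,3-trimethoxybenzene A5 would give the flavone A6. Asymmetric conjugate reduction or hydrogenation of C2=C3 would follow. The assembly is attractive, but it was turned down for these reasons.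
- The stereo-defining step must bring hydride to a fully substituted β-carbon of a vinylogous ester that receives electron density from O1, ring A and ring B. This is the least electrophilic position available.
- Conditions strong enough for that also reduce C4=O, giving the flavan-4-ol A7, which then needs reoxidation.
- Iodination, carbonylation, reduction and reoxidation make four steps, and fragment union and stereocontrol are separate operations.

**Alternative 3:** disconnection C4–C4a with the stereocenter already in place. Mitsunobu etherification of ethyl (R)-3-hydroxy-3-(3,4,5-trimethoxyphenyl)propanoate A8 with 1, with inversion, followed by saponification, would give the (S)-β-aryloxy acid A9. Intramolecular Friedel–Crafts acylation at either of the two equivalent ortho positions would close ring C. It was turned down for these reasons.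
- The closure needs a strong Brønsted or Lewis acid. Under these conditions the benzylic C2–O bond can ionise, since it has an aryloxy leaving group and a cation stabilised by the para methoxy group of ring B. The consequences are racemisation and recombination through carbon of ring A instead of oxygen.
- Saponification of a β-aryloxy ester invites E1cB loss of the phenoxide.
- The Mitsunobu step at an electron-rich benzylic alcohol is not securely SN2.
- At least five steps are needed.

Key step: step 3

Remark on the chemistry: (S)-MeO-F12-BIPHEP stands for (S)-(6,6'-dimethoxybiphenyl-2,2'-diyl)bis[bis(3,4,5-trifluorophenyl)phosphane]; the (S) antipode is assigned from the quadrant model by analogy with cyclic enones, and a reversed sense would be corrected by taking the equally available (R) antipode without any change of the route.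

## Route

Step 1
Reactants: 1 3,4,5-trimethoxyphenol
Product: 2 1-(6-hydroxy-2,3,4-trimethoxyphenyl)ethan-1-one
Conditions: AcOH, BF3·OEt2 (3 equiv), 85 °C; then H2O
Reagents that add atoms: acetic acid, CC(=O)O
Why: Friedel–Crafts C-acylation of an activated phenol with the BF3-activated acid; the only two free positions of 1 are equivalent by symmetry, so a single regioisomer is possible, and the hydrogen-bonded o-hydroxy ketone is deactivated toward a second acylation. No stereocenter is formed.

Step 2
Reactants: 2 1-(6-hydroxy-2,3,4-trimethoxyphenyl)ethan-1-one
Product: 4 5,6,7-trimethoxy-4H-chromen-4-one, via enaminone 3 (not isolated)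
Conditions: Me2NCH(OMe)2 (2 equiv), toluene, 100 °C; concentrate; then conc. HCl, CH2Cl2, 40 °C
Reagents that add atoms: N,N-dimethylformamide dimethyl acetal, COC(OC)N(C)C
Why: Aminomethylenation of the methyl ketone gives the push–pull enaminone 3; protonation turns its β-carbon into an iminium-type acceptor, the phenolic oxygen adds and dimethylamine is expelled (addition–elimination), which closes ring C. This is the standard enaminone route to 2,3-unsubstituted chromones and is established for 2-hydroxy-4,6-dialkoxyacetophenones; no stereocenter is formed.

Step 3
Reactants: 4 5,6,7-trimethoxy-4H-chromen-4-one, 5 (3,4,5-trimethoxyphenyl)boronic acid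
Product: 6 (2S)-5,6,7-trimethoxy-2-(3,4,5-trimethoxyphenyl)-2,3-dihydro-4H-chromen-4-one
Conditions: [Rh(OH)(cod)]2 (1.5 mol %), (S)-MeO-F12-BIPHEP (3.3 mol %), toluene, 50 °C, 30 min; then 4, 5 (2 equiv, in portions), toluene/H2O (10:1), 30 °C
Reagents that add atoms: none
Why: Hayashi–Miyaura asymmetric 1,4-addition, a reaction type with close precedent on chromones, 5,7-dioxygenated ones included. Mechanism: 5 transmetalates to the hydroxo complex of monovalent rhodium, 4 binds through C2=C3, syn migratory insertion forms C2–C1' and puts rhodium on C3, the C-bound enolate relaxes to the oxa-π-allyl form over C3–C4–O, and water protonates C3 and returns Rh–OH, so that no external base is needed. No ring is closed in this step; rings A and C are in place and ring B is joined to them. C2, the only new stereocenter, is set by the catalyst alone: the P-aryl groups of the axially chiral bisphosphine block two diagonal quadrants, the flat benzopyranone fits only with ring A in an open quadrant, and the (S) ligand should then deliver the aryl group to the Re face of C2 (O1 > C3 > H), the spatial mode in which (S)-biaryl bisphosphines give (S)-3-arylcyclohexanones and which here reads as 2S. The step needs 1,4- over 1,2-selectivity, and the substrate secures it, because C4=O is a vinylogous ester carbonyl shielded by the peri C5 methoxy group, which also protects the ketone of 6 from a second arylation. It needs an insertion that outruns protodeboronation of 5, which the free C2'/C6' positions of 5 (fast transmetalation) and the electron-poor 3,4,5-trifluorophenyl groups on phosphorus (more electrophilic rhodium, stronger binding of the electron-rich enone) are chosen to provide. It needs protonation of the enolate before O1 is expelled: β-aryloxy elimination asks for a syn-coplanar Rh–C3–C2–O1 array, which the six-membered ring does not allow after syn addition, and water is present in excess. The neutral two-phase medium at 30 °C keeps 6 away from the retro-oxa-Michael pathway, so that the configuration once set should persist.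

## Compound list

1 | 3,4,5-trimethoxyphenol | COc1cc(O)cc(OC)c1OC | starting material
2 | 1-(6-hydroxy-2,3,4-trimethoxyphenyl)ethan-1-one | CC(=O)c1c(O)cc(OC)c(OC)c1OC | intermediate
3 | (E)-3-(dimethylamino)-1-(6-hydroxy-2,3,4-trimethoxyphenyl)prop-2-en-1-one | CN(C)/C=C/C(=O)c1c(O)cc(OC)c(OC)c1OC | intermediate
4 | 5,6,7-trimethoxy-4H-chromen-4-one | COc1cc2occc(=O)c2c(OC)c1OC | intermediate
5 | (3,4,5-trimethoxyphenyl)boronic acid | COc1cc(B(O)O)cc(OC)c1OC | starting material
6 | (2S)-5,6,7-trimethoxy-2-(3,4,5-trimethoxyphenyl)-2,3-dihydro-4H-chromen-4-one | COc1cc([C@@H]2CC(=O)c3c(cc(OC)c(OC)c3OC)O2)cc(OC)c1OC | target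

## Step count and risks

Total step count: 3. Longest linear sequence: 3 (1 → 2 → 4 → 6); 5 enters in the last step.

**Step 3 (key step).** Two things are most likely to go wrong.
- Insertion may be slow. The enone of 4 is a vinylogous ester made still more electron-rich by three methoxy donors, so protodeboronation of 5 could consume the aryl donor first.
- Enantiomeric purity may erode, either through a background reaction at rhodium that still carries cod after incomplete ligand exchange, or through ring opening at the enolate stage.

The fallback sets out from 2 and returns at 6. Claisen–Schmidt condensation of 2 with the aldehyde A1 (KOH, EtOH) would give the (E)-2'-hydroxychalcone F1, the same compound as A2. NaOAc in refluxing EtOH would close it to the racemic flavanone F2. F2 would then be resolved kinetically by asymmetric transfer hydrogenation (RuCl(p-cymene)[(R,R)-TsDPEN], HCO2H/NEt3, EtOAc). In the 2R enantiomer the catalyst preference for a 4R alcohol and the substrate preference for the cis product coincide. That enantiomer should therefore be reduced to the (2R,4R)-flavan-4-ol F3, while the 2S ketone, which is 6, is left behind and separated by chromatography. The price is that at most half of F2 can end up as 6.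

**Step 2.** Methyl transfer from the amide acetal to the phenolic oxygen may compete. The acetyl group sits between two ortho substituents and condenses slowly at the temperature required, and a blocked phenol cannot close ring C.

The fallback sets out from 1 and returns at 4. It closes ring C through C4–C4a instead of O1–C2. DABCO-catalysed oxa-Michael addition of 1 to ethyl propiolate (CH2Cl2, room temperature) would give ethyl (E)-3-(3,4,5-trimethoxyphenoxy)acrylate F4. LiOH in THF/H2O would give (E)-3-(3,4,5-trimethoxyphenoxy)acrylic acid F5. Cyclodehydration in P2O5/MeSO3H would acylate one of the two equivalent ortho positions to give 4; protonation of the enol ether allows the E/Z rotation that the closure needs.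

**Step 1.** The hot Lewis acid may cause chelation-assisted loss of the methyl group from the methoxy group next to the new carbonyl. The reaction may also stall at O-acylation.

The fallback sets out from 1 and returns at 2. It reverses the polarity of the C–C bond formation. MOMCl/iPr2NEt would give 1,2,3-trimethoxy-5-(methoxymethoxy)benzene F6. n-BuLi (THF, 0 °C) would lithiate the position flanked by the OMOM and OMe groups, which is the only kind of ring C–H present. N-Methoxy-N-methylacetamide would then give 1-[2,3,4-trimethoxy-6-(methoxymethoxy)phenyl]ethan-1-one F7. HCl in MeOH would release 2.

## Further compounds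

F1 | step 3 | (E)-1-(6-hydroxy-2,3,4-trimethoxyphenyl)-3-(3,4,5-trimethoxyphenyl)prop-2-en-1-one | COc1cc(/C=C/C(=O)c2c(O)cc(OC)c(OC)c2OC)cc(OC)c1OC
F2 | step 3 | rac-5,6,7-trimethoxy-2-(3,4,5-trimethoxyphenyl)-2,3-dihydro-4H-chromen-4-one (racemate, no descriptor) | COc1cc(C2CC(=O)c3c(cc(OC)c(OC)c3OC)O2)cc(OC)c1OC
F3 | step 3 | (2R,4R)-5,6,7-trimethoxy-2-(3,4,5-trimethoxyphenyl)-3,4-dihydro-2H-chromen-4-ol | COc1cc([C@H]2C[C@@H](O)c3c(cc(OC)c(OC)c3OC)O2)cc(OC)c1OC
F4 | step 2 | ethyl (E)-3-(3,4,5-trimethoxyphenoxy)acrylate | CCOC(=O)/C=C/Oc1cc(OC)c(OC)c(OC)c1
F5 | step 2 | (E)-3-(3,4,5-trimethoxyphenoxy)acrylic acid | OC(=O)/C=C/Oc1cc(OC)c(OC)c(OC)c1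
F6 | step 1 | 1,2,3-trimethoxy-5-(methoxymethoxy)benzene | COCOc1cc(OC)c(OC)c(OC)c1
F7 | step 1 | 1-[2,3,4-trimethoxy-6-(methoxymethoxy)phenyl]ethan-1-one | COCOc1cc(OC)c(OC)c(OC)c1C(C)=O
A1 | alternative 1 | 3,4,5-trimethoxybenzaldehyde | COc1cc(C=O)cc(OC)c1OC
A2 | alternative 1 | (E)-1-(6-hydroxy-2,3,4-trimethoxyphenyl)-3-(3,4,5-trimethoxyphenyl)prop-2-en-1-one | COc1cc(/C=C/C(=O)c2c(O)cc(OC)c(OC)c2OC)cc(OC)c1OC
A3 | alternative 1 | tert-butyl 2-(6-hydroxy-2,3,4-trimethoxybenzoyl)-3-(3,4,5-trimethoxyphenyl)prop-2-enoate (alkene geometry not defined) | COc1cc(C=C(C(=O)OC(C)(C)C)C(=O)c2c(O)cc(OC)c(OC)c2OC)cc(OC)c1OC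
A4 | alternative 2 | 2-iodo-3,4,5-trimethoxyphenol | COc1cc(O)c(I)c(OC)c1OC
A5 | alternative 2 | 5-ethynyl-1,2,3-trimethoxybenzene | C#Cc1cc(OC)c(OC)c(OC)c1
A6 | alternative 2 | 5,6,7-trimethoxy-2-(3,4,5-trimethoxyphenyl)-4H-chromen-4-one | COc1cc(-c2cc(=O)c3c(OC)c(OC)c(OC)cc3o2)cc(OC)c1OC
A7 | alternative 2 | (2S,4S)-5,6,7-trimethoxy-2-(3,4,5-trimethoxyphenyl)-3,4-dihydro-2H-chromen-4-ol | COc1cc([C@@H]2C[C@H](O)c3c(cc(OC)c(OC)c3OC)O2)cc(OC)c1OC
A8 | alternative 3 | ethyl (R)-3-hydroxy-3-(3,4,5-trimethoxyphenyl)propanoate | CCOC(=O)C[C@@H](O)c1cc(OC)c(OC)c(OC)c1
A9 | alternative 3 | (S)-3-(3,4,5-trimethoxyphenoxy)-3-(3,4,5-trimethoxyphenyl)propanoic acid | COc1cc([C@H](CC(=O)O)Oc2cc(OC)c(OC)c(OC)c2)cc(OC)c1OC
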